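Everything rests on opening ring A at C4–C5. Its oxygens at C4 and C6 are meta to each other and flank the alkylated C5, the pattern of an enolised cyclic 1,3-diketone, so C4 is traced to an ester carbon on a furan and C6 to a side-chain ketone. A single intramolecular Claisen condensation with aromatisation then closes ring A, creates both phenols, puts the (R)-configured chain on C5 and leaves C7 as CH. The substrate is a 2-aryl-5-(2-oxoalkyl)furan-3,4-diester carrying the silylated (R)-carbinol in the chain and a silylated ring B; the ester not used in the closure later becomes the C3 formyl group.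

Key step: step 9

Remark: benzofuran numbering is used for the target and the benzofuran intermediates (aryl on C2, formyl carbon on C3, hydroxyl on C4, chain on C5, methoxyl on C6); the carbinol centre is (R) from the lactone acid to the target because no step breaks its C–O bond, and 4-bromo-3-methoxyphenol and 4,5-dimethyloxazole are taken as commercial.

Step 1
Reactants: 1 4-bromo-3-methoxyphenol
Product: 2 (4-bromo-3-methoxyphenoxy)triisopropylsilane
Conditions: TIPSCl, imidazole, DMF, rt
Reagents that add atoms: triisopropylsilyl chloride, CC(C)[Si](Cl)(C(C)C)C(C)C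
Why: Imidazole-promoted O-silylation of a phenol, chosen because the bulky aryl silyl ether should tolerate organolithium and amide bases and leave with fluoride at the end.

Step 2
Reactants: 3 4,5-dimethyloxazole; 2 (4-bromo-3-methoxyphenoxy)triisopropylsilane
Product: 6 2-[2-methoxy-4-(triisopropylsilyloxy)phenyl]-4,5-dimethyloxazole, via 2-lithio-4,5-dimethyloxazole 4 (not isolated), via (4,5-dimethyloxazol-2-yl)zinc chloride 5 (not isolated)
Conditions: n-BuLi, THF, −78 °C; ZnCl2, −78 °C → rt; then 2, Pd2(dba)3 (2 mol %), XPhos (8 mol %), THF, 65 °C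
Reagents that add atoms: none
Why: C2–H is the most acidic position of the oxazole, transmetalation to zinc holds the ring closed, and the Negishi coupling with the aryl bromide runs under neutral conditions that spare the silyl ether.

Step 3
Reactants: 6 2-[2-methoxy-4-(triisopropylsilyloxy)phenyl]-4,5-dimethyloxazole; 7 dimethyl acetylenedicarboxylate
Product: 9 dimethyl 2-[2-methoxy-4-(triisopropylsilyloxy)phenyl]-5-methylfuran-3,4-dicarboxylate, via 7-oxa-2-azanorbornadiene cycloadduct 8 (not isolated)
Conditions: toluene, 130 °C, sealed tube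
Reagents that add atoms: none
Why: Diels–Alder addition of the alkyne across C2 and C5 of the electron-rich oxazole followed by retro-Diels–Alder loss of acetonitrile (N3 and C4 with its methyl) is the established oxazole-to-furan exchange, and this extrusion is the only productive fragmentation, so aryl and methyl end up on the two furan α-carbons.

Step 4
Reactants: 10 (R)-5-oxotetrahydrofuran-2-carboxylic acid
Product: 12 (R)-5-acetyldihydrofuran-2(3H)-one, via (R)-5-oxotetrahydrofuran-2-carbonyl chloride 11 (not isolated)
Conditions: (COCl)2, DMF (cat.), CH2Cl2, 0 °C → rt, evaporate; MeMgBr (1.05 equiv), Fe(acac)3 (3 mol %), THF, −78 °C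
Reagents that add atoms: methylmagnesium bromide, C[Mg]Br
Why: Base-free chloride formation cannot racemise the α-acyloxy centre through a ketene, and the iron-catalysed cross-coupling of the acid chloride with the Grignard reagent at −78 °C should outrun addition to the lactone or to the ketone formed, so the stereocentre is carried over unchanged.

Step 5
Reactants: 12 (R)-5-acetyldihydrofuran-2(3H)-one
Product: 13 (R)-5-(prop-1-en-2-yl)dihydrofuran-2(3H)-one
Conditions: Zn, CH2Br2, TiCl4, THF/CH2Cl2, 0 °C → rt
Reagents that add atoms: dibromomethane, BrCBr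
Why: Takai–Lombardo methylenation uses a non-basic zinc/titanium methylene reagent that converts ketones but not lactones and does not enolise the substrate, so the adjacent (R)-centre keeps its configuration.

Step 6
Reactants: 13 (R)-5-(prop-1-en-2-yl)dihydrofuran-2(3H)-one
Product: 14 (4R)-4-hydroxy-N-methoxy-N,5-dimethylhex-5-enamide
Conditions: MeNH(OMe)·HCl, i-PrMgCl, THF, −20 °C; then 13, −20 → 0 °C
Reagents that add atoms: N,O-dimethylhydroxylamine hydrochloride, CNOC.Cl
Why: The chloromagnesium amide opens the γ-lactone at the acyl carbon (aminolysis to a Weinreb amide) without touching the C–O bond of the stereocentre, and the hydroxy amide is taken on crude to forestall relactonisation.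

Step 7
Reactants: 14 (4R)-4-hydroxy-N-methoxy-N,5-dimethylhex-5-enamide
Product: 15 (4R)-4-(tert-butyldimethylsilyloxy)-N-methoxy-N,5-dimethylhex-5-enamide
Conditions: TBSCl, imidazole, DMF, rt
Reagents that add atoms: tert-butyldimethylsilyl chloride, CC(C)(C)[Si](C)(C)Cl
Why: Standard silylation of a secondary alcohol, which locks the chain open and gives an ether that tolerates the amide bases and the hydride used later.

Step 8
Reactants: 9 dimethyl 2-[2-methoxy-4-(triisopropylsilyloxy)phenyl]-5-methylfuran-3,4-dicarboxylate; 15 (4R)-4-(tert-butyldimethylsilyloxy)-N-methoxy-N,5-dimethylhex-5-enamide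
Product: 17 dimethyl 2-[(5R)-5-(tert-butyldimethylsilyloxy)-6-methyl-2-oxohept-6-en-1-yl]-5-[2-methoxy-4-(triisopropylsilyloxy)phenyl]furan-3,4-dicarboxylate, via furylmethyllithium 16 (not isolated)
Conditions: LiN(i-Pr)2 (1.05 equiv), THF, −78 °C; then 15, −78 → −40 °C; aq. NH4Cl
Reagents that add atoms: none
Why: The furan α-methyl group, activated through the ring by the neighbouring 3-ester, undergoes lateral lithiation as 2-methyl-3-furoates and o-toluates do, and the carbanion acylates once on the Weinreb amide because the chelated tetrahedral adduct lasts until work-up, so the acidic product ketone never meets the base.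

Step 9
Reactants: 17 dimethyl 2-[(5R)-5-(tert-butyldimethylsilyloxy)-6-methyl-2-oxohept-6-en-1-yl]-5-[2-methoxy-4-(triisopropylsilyloxy)phenyl]furan-3,4-dicarboxylate
Product: 19 methyl 5-[(2R)-2-(tert-butyldimethylsilyloxy)-3-methylbut-3-en-1-yl]-4,6-dihydroxy-2-[2-methoxy-4-(triisopropylsilyloxy)phenyl]-1-benzofuran-3-carboxylate, via cyclic 4,6-diketone 18 (not isolated)
Conditions: LiN(i-Pr)2 (3.0 equiv), THF, −78 → 0 °C; AcOH, then aq. NH4Cl
Reagents that add atoms: none
Why: The first equivalent of amide base removes a furylic proton (future C7–H) and gives a delocalised enolate that cannot close a ring, the next equivalent deprotonates the chain-side α-carbon (future C5), and this carbon adds to the carbonyl of the neighbouring furan ester (future C4), methoxide leaves, and diketone 18 loses two further protons to become the resorcinol dianion, which drains every equilibrium. The closest known reaction type is the base-induced Claisen cyclisation of 2-(2-oxoalkyl)aryl esters to 1,3-dihydroxyarenes, the flask version of polyketide phenol formation. Ring A closes in the 6-(enolexo)-exo-trig mode. No stereocentre is created, since C5 of 18 is sp3 only in passing, and the (R)-carbinol cannot epimerise or be eliminated because its silyloxy group is γ to the ketone. The selectivity needed is which enolate carbon meets which ester, and ring size settles it: the furylic carbon could only make a four-membered ring with the same ester and the chain-side carbon a seven-membered, non-aromatisable ring with the far ester, so only the C5–C4 bond forms and the far ester is kept for C3. O-Acylation to a six-membered enol lactone is reopened by the lithium methoxide set free, whereas C-acylation is sealed by aromatisation.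

Step 10
Reactants: 19 methyl 5-[(2R)-2-(tert-butyldimethylsilyloxy)-3-methylbut-3-en-1-yl]-4,6-dihydroxy-2-[2-methoxy-4-(triisopropylsilyloxy)phenyl]-1-benzofuran-3-carboxylate
Product: 20 methyl 5-[(2R)-2-(tert-butyldimethylsilyloxy)-3-methylbut-3-en-1-yl]-4-hydroxy-6-methoxy-2-[2-methoxy-4-(triisopropylsilyloxy)phenyl]-1-benzofuran-3-carboxylate
Conditions: MeI (1.1 equiv), K2CO3 (1.1 equiv), acetone, rt
Reagents that add atoms: iodomethane, CI
Why: Williamson methylation under mild carbonate conditions should take the C6 hydroxyl, the more acidic and more accessible phenol, because the C4 hydroxyl is hydrogen-bonded to the C3 ester carbonyl and boxed in between that ester and the C5 chain.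

Step 11
Reactants: 20 methyl 5-[(2R)-2-(tert-butyldimethylsilyloxy)-3-methylbut-3-en-1-yl]-4-hydroxy-6-methoxy-2-[2-methoxy-4-(triisopropylsilyloxy)phenyl]-1-benzofuran-3-carboxylate
Product: 21 5-[(2R)-2-(tert-butyldimethylsilyloxy)-3-methylbut-3-en-1-yl]-3-(hydroxymethyl)-6-methoxy-2-[2-methoxy-4-(triisopropylsilyloxy)phenyl]-1-benzofuran-4-ol
Conditions: i-Bu2AlH (4 equiv), CH2Cl2, −78 → 0 °C; aq. potassium sodium tartrate
Reagents that add atoms: none
Why: Complete hydride reduction of the methyl ester to the primary alcohol (one equivalent being spent on the phenol) is dependable where a partial reduction would not be, the silyl ethers, alkene and aryl ethers are inert, and the crude alcohol is oxidised at once.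

Step 12
Reactants: 21 5-[(2R)-2-(tert-butyldimethylsilyloxy)-3-methylbut-3-en-1-yl]-3-(hydroxymethyl)-6-methoxy-2-[2-methoxy-4-(triisopropylsilyloxy)phenyl]-1-benzofuran-4-ol
Product: 22 5-[(2R)-2-(tert-butyldimethylsilyloxy)-3-methylbut-3-en-1-yl]-4-hydroxy-6-methoxy-2-[2-methoxy-4-(triisopropylsilyloxy)phenyl]-1-benzofuran-3-carbaldehyde
Conditions: MnO2 (activated, excess), CH2Cl2, rt
Reagents that add atoms: none
Why: Activated MnO2 oxidises the heterobenzylic primary alcohol selectively to the aldehyde, as in the oxidation of salicyl alcohols, and stops there while the secondary alcohol is still silylated.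

Step 13
Reactants: 22 5-[(2R)-2-(tert-butyldimethylsilyloxy)-3-methylbut-3-en-1-yl]-4-hydroxy-6-methoxy-2-[2-methoxy-4-(triisopropylsilyloxy)phenyl]-1-benzofuran-3-carbaldehyde
Product: 23 4-hydroxy-5-[(2R)-2-hydroxy-3-methylbut-3-en-1-yl]-2-(4-hydroxy-2-methoxyphenyl)-6-methoxy-1-benzofuran-3-carbaldehyde
Conditions: Bu4NF (3 equiv), AcOH (3 equiv), THF, 0 °C → rt
Reagents that add atoms: none
Why: Fluoride cleaves the aryl triisopropylsilyl ether and the secondary tert-butyldimethylsilyl ether in one operation, and the acetic acid buffer keeps the medium near neutral so that the non-enolisable aldehyde, the phenols and the allylic alcohol, whose (R)-configuration is untouched, are not disturbed.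

Compound list

1 | 4-bromo-3-methoxyphenol | COc1cc(O)ccc1Br | starting material
2 | (4-bromo-3-methoxyphenoxy)triisopropylsilane | COc1cc(O[Si](C(C)C)(C(C)C)C(C)C)ccc1Br | intermediate
3 | 4,5-dimethyloxazole | Cc1ncoc1C | starting material
4 | 2-lithio-4,5-dimethyloxazole | [Li]c1nc(C)c(C)o1 | intermediate
5 | (4,5-dimethyloxazol-2-yl)zinc chloride | Cl[Zn]c1nc(C)c(C)o1 | intermediate
6 | 2-[2-methoxy-4-(triisopropylsilyloxy)phenyl]-4,5-dimethyloxazole | Cc1nc(-c2ccc(O[Si](C(C)C)(C(C)C)C(C)C)cc2OC)oc1C | intermediate
7 | dimethyl acetylenedicarboxylate | COC(=O)C#CC(=O)OC | starting material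
8 | dimethyl 1-[2-methoxy-4-(triisopropylsilyloxy)phenyl]-3,4-dimethyl-7-oxa-2-azabicyclo[2.2.1]hepta-2,5-diene-5,6-dicarboxylate (racemic, transient) | CC1=NC2(c3ccc(O[Si](C(C)C)(C(C)C)C(C)C)cc3OC)OC1(C)C(C(=O)OC)=C2C(=O)OC | intermediate
9 | dimethyl 2-[2-methoxy-4-(triisopropylsilyloxy)phenyl]-5-methylfuran-3,4-dicarboxylate | Cc1oc(-c2ccc(O[Si](C(C)C)(C(C)C)C(C)C)cc2OC)c(C(=O)OC)c1C(=O)OC | intermediate
10 | (R)-5-oxotetrahydrofuran-2-carboxylic acid | OC(=O)[C@H]1CCC(=O)O1 | starting material
11 | (R)-5-oxotetrahydrofuran-2-carbonyl chloride | ClC(=O)[C@H]1CCC(=O)O1 | intermediate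
12 | (R)-5-acetyldihydrofuran-2(3H)-one | CC(=O)[C@H]1CCC(=O)O1 | intermediate
13 | (R)-5-(prop-1-en-2-yl)dihydrofuran-2(3H)-one | C=C(C)[C@H]1CCC(=O)O1 | intermediate
14 | (4R)-4-hydroxy-N-methoxy-N,5-dimethylhex-5-enamide | C=C(C)[C@H](O)CCC(=O)N(C)OC | intermediate
15 | (4R)-4-(tert-butyldimethylsilyloxy)-N-methoxy-N,5-dimethylhex-5-enamide | C=C(C)[C@H](O[Si](C)(C)C(C)(C)C)CCC(=O)N(C)OC | intermediate
16 | {3,4-bis(methoxycarbonyl)-5-[2-methoxy-4-(triisopropylsilyloxy)phenyl]furan-2-yl}methyllithium (drawn as the C-lithio form of the delocalised anion) | [Li]Cc1oc(-c2ccc(O[Si](C(C)C)(C(C)C)C(C)C)cc2OC)c(C(=O)OC)c1C(=O)OC | intermediate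
17 | dimethyl 2-[(5R)-5-(tert-butyldimethylsilyloxy)-6-methyl-2-oxohept-6-en-1-yl]-5-[2-methoxy-4-(triisopropylsilyloxy)phenyl]furan-3,4-dicarboxylate | C=C(C)[C@H](O[Si](C)(C)C(C)(C)C)CCC(=O)Cc1oc(-c2ccc(O[Si](C(C)C)(C(C)C)C(C)C)cc2OC)c(C(=O)OC)c1C(=O)OC | intermediate
18 | methyl 5-[(2R)-2-(tert-butyldimethylsilyloxy)-3-methylbut-3-en-1-yl]-2-[2-methoxy-4-(triisopropylsilyloxy)phenyl]-4,6-dioxo-4,5,6,7-tetrahydro-1-benzofuran-3-carboxylate (C5 epimers, present as enolate) | C=C(C)[C@H](O[Si](C)(C)C(C)(C)C)CC1C(=O)Cc2oc(-c3ccc(O[Si](C(C)C)(C(C)C)C(C)C)cc3OC)c(C(=O)OC)c2C1=O | intermediate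
19 | methyl 5-[(2R)-2-(tert-butyldimethylsilyloxy)-3-methylbut-3-en-1-yl]-4,6-dihydroxy-2-[2-methoxy-4-(triisopropylsilyloxy)phenyl]-1-benzofuran-3-carboxylate | C=C(C)[C@H](O[Si](C)(C)C(C)(C)C)Cc1c(O)cc2oc(-c3ccc(O[Si](C(C)C)(C(C)C)C(C)C)cc3OC)c(C(=O)OC)c2c1O | intermediate
20 | methyl 5-[(2R)-2-(tert-butyldimethylsilyloxy)-3-methylbut-3-en-1-yl]-4-hydroxy-6-methoxy-2-[2-methoxy-4-(triisopropylsilyloxy)phenyl]-1-benzofuran-3-carboxylate | C=C(C)[C@H](O[Si](C)(C)C(C)(C)C)Cc1c(OC)cc2oc(-c3ccc(O[Si](C(C)C)(C(C)C)C(C)C)cc3OC)c(C(=O)OC)c2c1O | intermediate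
21 | 5-[(2R)-2-(tert-butyldimethylsilyloxy)-3-methylbut-3-en-1-yl]-3-(hydroxymethyl)-6-methoxy-2-[2-methoxy-4-(triisopropylsilyloxy)phenyl]-1-benzofuran-4-ol | C=C(C)[C@H](O[Si](C)(C)C(C)(C)C)Cc1c(OC)cc2oc(-c3ccc(O[Si](C(C)C)(C(C)C)C(C)C)cc3OC)c(CO)c2c1O | intermediate
22 | 5-[(2R)-2-(tert-butyldimethylsilyloxy)-3-methylbut-3-en-1-yl]-4-hydroxy-6-methoxy-2-[2-methoxy-4-(triisopropylsilyloxy)phenyl]-1-benzofuran-3-carbaldehyde | C=C(C)[C@H](O[Si](C)(C)C(C)(C)C)Cc1c(OC)cc2oc(-c3ccc(O[Si](C(C)C)(C(C)C)C(C)C)cc3OC)c(C=O)c2c1O | intermediate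
23 | 4-hydroxy-5-[(2R)-2-hydroxy-3-methylbut-3-en-1-yl]-2-(4-hydroxy-2-methoxyphenyl)-6-methoxy-1-benzofuran-3-carbaldehyde | C=C(C)[C@H](O)Cc1c(OC)cc2oc(-c3ccc(O)cc3OC)c(C=O)c2c1O | target

Total step count: 13 (steps 1–3 build the furan, steps 4–7 the chain, steps 8–13 join and finish).
Longest linear sequence: 10 steps (compound 10 to compound 23 through steps 4–13).

Steps most likely to fail

Step 9. The furylic enolate may sit as a dead end because the second deprotonation on the chain side does not take place under aprotic amide-base conditions, or its oxygen may acylate to an enol lactone that is not reopened. The fallback sets out from 17 and closes the ring under reversible, protic conditions (NaOMe, MeOH, reflux). There the enolates interconvert freely, methoxide reopens any enol lactone, and methoxide exchange leaves the methyl esters unchanged. The alkyl silyl ether should survive but the aryl silyl ether will be lost, so the product would be methyl 5-[(2R)-2-(tert-butyldimethylsilyloxy)-3-methylbut-3-en-1-yl]-4,6-dihydroxy-2-(4-hydroxy-2-methoxyphenyl)-1-benzofuran-3-carboxylate F1. Treatment of F1 with TIPSCl (1.05 equiv) and imidazole in CH2Cl2 at 0 °C should favour the ring B phenol, the only one with two free ortho positions and no hydrogen bond, and so comes back to the route at 19.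

Step 8. The stabilised anion 16 may add slowly to the amide, so that on warming it is consumed by Claisen-type self-condensation with the ester groups of a second molecule of 9. The fallback sets out from 9 and from lactone 13, leaving out 14 and 15. Anion 16 (2 equiv, LiN(i-Pr)2, THF, −78 °C) is added to the γ-lactone 13, a stronger acyl acceptor whose cyclic tetrahedral alkoxide also resists over-addition; the second equivalent covers the case that the adduct opens to the acidic ketone. This should give dimethyl 2-[(5R)-5-hydroxy-6-methyl-2-oxohept-6-en-1-yl]-5-[2-methoxy-4-(triisopropylsilyloxy)phenyl]furan-3,4-dicarboxylate F2, in equilibrium with its five-membered lactol. Silylation of the open-chain secondary alcohol of F2 (TBSCl, imidazole, DMF, rt) comes back to the route at 17.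

Step 10. Methylation may run past the mono-ether onto the C4 hydroxyl, or carbonate may strip the ring B silyl group and the freed phenol be methylated as well. The fallback sets out from 19 and comes back at 20 without a new intermediate. It is a Mitsunobu etherification (MeOH, PPh3, diisopropyl azodicarboxylate, THF, 0 °C), a redox condensation that forms no free phenoxide, so silyl transfer and C-alkylation are excluded. It should engage only the phenol that can protonate the betaine, the C6 hydroxyl, which is not hydrogen-bonded.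

Further compounds

F1 | step 9 | methyl 5-[(2R)-2-(tert-butyldimethylsilyloxy)-3-methylbut-3-en-1-yl]-4,6-dihydroxy-2-(4-hydroxy-2-methoxyphenyl)-1-benzofuran-3-carboxylate | C=C(C)[C@H](O[Si](C)(C)C(C)(C)C)Cc1c(O)cc2oc(-c3ccc(O)cc3OC)c(C(=O)OC)c2c1O
F2 | step 8 | dimethyl 2-[(5R)-5-hydroxy-6-methyl-2-oxohept-6-en-1-yl]-5-[2-methoxy-4-(triisopropylsilyloxy)phenyl]furan-3,4-dicarboxylate | C=C(C)[C@H](O)CCC(=O)Cc1oc(-c2ccc(O[Si](C(C)C)(C(C)C)C(C)C)cc2OC)c(C(=O)OC)c1C(=O)OC
F0 | step 10 | none | none
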